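**Assumption:** The target SMILES has no stereocentres, and the biaryl axis is not configurationally stable (each ring has only one ortho substituent besides the aryl–aryl bond). No stereochemistry needs to be set. The target is the biaryl dimer of malabaricone C, linked from the catechol-ring C6 to the resorcinol-ring C3.

**Retrosynthesis**
1. Demethylate the octamethyl ether 13 with BBr3, the last step.
2. Hydrogenate two aryl-alkyne chains to the (CH2)8 linkers in one step (12 → 13).
3. Form the biaryl bond by Suzuki coupling of ring-A aryl-Bpin 11 with ring-B aryl bromide 7. Each half already carries its alkynyl aryl-ketone chain.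
4. Make both halves from one building block, 8-nonynoic acid (2). ArLi addition to the acid gives the 2,6-dimethoxyphenyl ketone, and Sonogashira coupling attaches the veratryl ring.
5. All four arenes come from commercial materials, so no ring is constructed. The order is ketone, then Sonogashira, then biaryl, then alkyne reduction, then demethylation.

**Route**

**Step 1**
Reactants: 1 (8-nonyn-1-ol)
Product: 2 (8-nonynoic acid)
Conditions: CrO3, H2SO4, acetone, 0 °C → rt
Reagents that add atoms: CrO3, O=[Cr](=O)=O (oxygen source)
Why: Jones oxidation takes the primary alcohol to the acid, and the terminal alkyne survives. No stereocentre is formed.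

**Step 2**
Reactants: 3 (1,3-dimethoxybenzene, 4.5 equiv) and 2
Product: 4 (1-(2,6-dimethoxyphenyl)non-8-yn-1-one)
Conditions: n-BuLi (4.5 equiv), THF, 0 °C → rt, 2 h to make ArLi; add 2, 0 °C → rt, 12 h; 1 M HCl quench
Reagents that add atoms: none
Why: Aryllithium addition to a carboxylic acid (two ArLi per acid) gives a stable dianionic tetrahedral intermediate that collapses to the ketone only on quench, so there is no tertiary alcohol. The extra equivalents cover the acid O–H and the alkyne C–H. No stereocentre is formed.

**Step 3**
Reactants: 4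
Product: 5 (1-(3-bromo-2,6-dimethoxyphenyl)non-8-yn-1-one)
Conditions: NBS (1.0 equiv), MeCN, 0 °C → rt, dark
Reagents that add atoms: NBS, O=C1CCC(=O)N1Br
Why: Electrophilic aromatic bromination goes to C3, which is ortho to one OMe and para to the other. The terminal alkyne does not react with NBS without Ag(I). No stereocentre is formed.

**Step 4**
Reactants: 5 and 6 (4-iodo-1,2-dimethoxybenzene)
Product: 7 (1-(3-bromo-2,6-dimethoxyphenyl)-9-(3,4-dimethoxyphenyl)non-8-yn-1-one)
Conditions: Pd(PPh3)2Cl2 (3 mol %), CuI (6 mol %), Et3N, THF, rt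
Reagents that add atoms: none
Why: Sonogashira coupling is chemoselective for the aryl iodide at rt, and the hindered, electron-rich ortho-OMe aryl bromide is untouched. No stereocentre is formed.

**Step 5**
Reactants: 8 (4-bromo-1,2-dimethoxybenzene)
Product: 9 (1-bromo-2-iodo-4,5-dimethoxybenzene)
Conditions: NIS (1.05 equiv), cat. TFA, MeCN, rt
Reagents that add atoms: NIS, O=C1CCC(=O)N1I
Why: Electrophilic iodination occurs para to an OMe and ortho to Br, the same regiochemistry as the known veratrole dibromination. No stereocentre is formed.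

**Step 6**
Reactants: 4 and 9
Product: 10 (9-(2-bromo-4,5-dimethoxyphenyl)-1-(2,6-dimethoxyphenyl)non-8-yn-1-one)
Conditions: Pd(PPh3)2Cl2 (3 mol %), CuI (6 mol %), Et3N, THF, rt → 40 °C
Reagents that add atoms: none
Why: Sonogashira coupling at the C–I bond leaves the ortho C–Br for the later borylation and Suzuki coupling. No stereocentre is formed.

**Step 7**
Reactants: 10
Product: 11 (aryl-Bpin of 10)
Conditions: B2pin2 (1.2 equiv), PdCl2(dppf) (5 mol %), KOAc, dioxane, 90 °C
Reagents that add atoms: B2pin2, CC1(C)OB(OC1(C)C)B1OC(C)(C)C(C)(C)O1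
Why: Miyaura borylation converts the aryl bromide to the boronate, and the ketone and alkyne are tolerated. No stereocentre is formed.

**Step 8**
Reactants: 11 (1.3 equiv) and 7
Product: 12 (the biaryl diyne)
Conditions: Pd2(dba)3 (2.5 mol %), SPhos (10 mol %), K3PO4, toluene/H2O, 100 °C
Reagents that add atoms: none
Why: Suzuki–Miyaura coupling forms the biaryl bond. The bulky biaryl phosphine handles the di-ortho-substituted, electron-rich partners. There is no stereocentre, and the axis is not stable.

**Step 9**
Reactants: 12
Product: 13 (octamethyl ether with both chains saturated)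
Conditions: H2 (1 atm), 10% Pd/C, EtOAc, rt
Reagents that add atoms: none (H2 only)
Why: Catalytic hydrogenation reduces both internal aryl alkynes to alkanes. No aryl bromide remains to be hydrogenolysed, and the twisted 2,6-dimethoxyaryl ketones are inert. No stereocentre is formed.

**Step 10**
Reactants: 13
Product: 14 (Giganteone A)
Conditions: BBr3 (about 3 equiv per OMe, 24 equiv total), CH2Cl2, −78 °C → rt, 24 h; MeOH then H2O quench
Reagents that add atoms: none (BBr3, BBr3, is lost as boron/bromide; only H is added)
Why: BBr3 cleaves all eight aryl methyl ethers (O-demethylation) and leaves the alkyl chains and ketones intact. The target has no stereocentres.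

**Compound list**

| No. | Name | SMILES | Role |
|---|---|---|---|
| 1 | 8-nonyn-1-ol | C#CCCCCCCCO | starting material |
| 2 | 8-nonynoic acid | C#CCCCCCCC(=O)O | intermediate |
| 3 | 1,3-dimethoxybenzene | COc1cccc(OC)c1 | starting material |
| 4 | 1-(2,6-dimethoxyphenyl)non-8-yn-1-one | C#CCCCCCCC(=O)c1c(OC)cccc1OC | intermediate |
| 5 | 1-(3-bromo-2,6-dimethoxyphenyl)non-8-yn-1-one | C#CCCCCCCC(=O)c1c(OC)ccc(Br)c1OC | intermediate |
| 6 | 4-iodo-1,2-dimethoxybenzene | COc1ccc(I)cc1OC | starting material |
| 7 | 1-(3-bromo-2,6-dimethoxyphenyl)-9-(3,4-dimethoxyphenyl)non-8-yn-1-one | COc1ccc(C#CCCCCCCC(=O)c2c(OC)ccc(Br)c2OC)cc1OC | intermediate |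
| 8 | 4-bromo-1,2-dimethoxybenzene | COc1ccc(Br)cc1OC | starting material |
| 9 | 1-bromo-2-iodo-4,5-dimethoxybenzene | COc1cc(Br)c(I)cc1OC | intermediate |
| 10 | 9-(2-bromo-4,5-dimethoxyphenyl)-1-(2,6-dimethoxyphenyl)non-8-yn-1-one | COc1cc(Br)c(C#CCCCCCCC(=O)c2c(OC)cccc2OC)cc1OC | intermediate |
| 11 | Aryl-Bpin of 10 | COc1cc(B2OC(C)(C)C(C)(C)O2)c(C#CCCCCCCC(=O)c2c(OC)cccc2OC)cc1OC | intermediate |
| 12 | Biaryl diyne | COc1cc(-c2ccc(OC)c(C(=O)CCCCCCC#Cc3ccc(OC)c(OC)c3)c2OC)c(C#CCCCCCCC(=O)c2c(OC)cccc2OC)cc1OC | intermediate |
| 13 | Giganteone A octamethyl ether | COc1cc(-c2ccc(OC)c(C(=O)CCCCCCCCc3ccc(OC)c(OC)c3)c2OC)c(CCCCCCCCC(=O)c2c(OC)cccc2OC)cc1OC | intermediate |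
| 14 | Giganteone A (achiral) | O=C(CCCCCCCCc1cc(O)c(O)cc1-c1ccc(O)c(C(=O)CCCCCCCCc2ccc(O)c(O)c2)c1O)c1c(O)cccc1O | target |

**Total steps:** 10
**Longest linear sequence:** 7 (1 → 2 → 4 → 10 → 11 → 12 → 13 → 14)

**Three steps most likely to fail**
1. **Step 8 (hindered Suzuki coupling, with protodeboronation risk).**
   - Fallback: make the biaryl first from small pieces. Couple commercial 2,4-dimethoxyphenylboronic acid to iodide 9 at the C–I bond. Then add the chains afterwards: Sonogashira at the ring-A bromide, and C3′ lithiation with Weinreb acylation on ring B.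
2. **Step 2 (hindered 2,6-dimethoxyphenyllithium adding to the acid dianion; low conversion or alkynyl side reactions).**
   - Fallback: oxidise 1 to 8-nonynal, add ArLi to give the secondary alcohol, then oxidise with DMP to the ketone. The Weinreb amide route is an alternative.
3. **Step 3 (NBS monobromination with over-bromination or ketone α-bromination).**
   - Fallback: introduce the bromoarene as the nucleophile. Lithiate 1-bromo-2,4-dimethoxybenzene at C3 with LiTMP and add acid 2 to give 5 directly.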